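## Structural features

Ring labels used throughout: ring A is the benzene ring of the dihydrobenzofuran, ring B the catechol on the methine, ring C the pyran of the flavan, ring D the benzene ring of the flavan that carries C8, ring E the catechol on flavan C2.

- The target is (+)-catechin (rings C, D, E; flavan C2 R, C3 S, trans) whose C8 carries an sp3 methine. That methine also bears ring B and C2 of a 4,6-dihydroxy-2,3-dihydrobenzofuran (ring A fused to the furan).
- There are four stereocentres. The flavan pair comes from the chiral pool. The methine (R) and the adjacent furan C2 (S) form an exocyclic vicinal pair, five bonds from the flavan centres, so the catechin core cannot be expected to steer them.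
- Nine hydroxyls (eight phenolic, one secondary) make the free compound sensitive to air and base. The flavan O1–C2 bond is a benzylic ether of an electron-rich ring and can ionise in acid. Rings A and D are phloroglucinol-type and react readily with electrophiles and oxidants.
- The real difficulty is the methine. It is crowded between the two ortho oxygens of ring D (O7 and O1 at C8a) and it is doubly benzylic. A carbonyl on the neighbouring carbon would let it enolise and lose its configuration.
- Both new centres must therefore be set by reagents, and the carbon next to the methine should never pass through the aldehyde or ketone oxidation level.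
- The key step uses the fact that furan C3 is a benzylic CH2 on ring A and furan C2 is an oxygen-bearing carbon next to the methine. The C2–C3 bond can be made by moving the ring A benzyl group from boron onto a carbamate-bearing carbanion carbon. Boron stays on C2 as the latent furan oxygen, and an ortho bromine on ring A is kept for the O1–C7a closure.

## Logic of the disconnections

22 to 21: the nine O–CH2Ph bonds are cut. Benzyl is the one group that leaves all phenols and the 3-hydroxyl in a single neutral hydrogenolysis, which suits an acid-, base- and air-sensitive polyphenol. The forward step must not open the flavan O1–C2 ether.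

21 to 20: the furan O1–C7a (aryl–oxygen) bond is cut. This leaves a secondary alcohol and an ortho aryl bromide. The closure must form the aryl C–O bond and leave the carbinol C–O bond alone, so that furan C2 keeps its configuration.

20 to 19: the C2–O bond is traced to a C2–B bond. Oxidation of a boronic ester goes with retention, so the configuration at C2 is decided one step earlier.

19 to 9 + 16: the furan C2–C3 bond is cut. This is the only cut that separates the ring A piece cleanly from the methine-bearing half and at the same time creates C2 under reagent control. The forward step needs selective deprotonation next to the carbamate oxygen of 9 in the presence of a more acidic methine and many O-benzyl CH2 groups, and a boron partner that tolerates an aryl bromide.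

9 to 8: the carbamate acyl–oxygen bond is cut. The demand is only a clean acylation of a hindered primary alcohol.

8 to 5 + 6 (through 7): the methine–ring B bond and the terminal C–O bond (as C–B) are cut across a vinyl group. Both atoms are added to a C8 vinyl group in one operation, so the carbon next to the methine is never a carbonyl and carries no leaving group. The forward step must choose one face of the vinyl group by catalyst control, because the flavan centres are too remote.

5 to 4 to 3 to 2 to 1: the vinyl–C8 bond, the 3-O-benzyl bond, the C8–Br bond and the four phenolic O-benzyl bonds are cut in turn. C8 is the more reactive free position of ring D in 2, so bromination supplies the handle. 1 brings rings C, D, E and both flavan stereocentres.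

16 to 13 to 12 to 10: the benzylic C–B bond is traced to an aldehyde carbon through its tosylhydrazone, and the formyl carbon to a formylation of 10. A metal-free borylation is wanted so that the aryl C–Br bond survives. 10 already carries benzyl ethers, so no protecting-group exchange is needed on ring A.

## Other disconnections considered

Alternative 1: The cut is flavan C4–C4a, with the C3 hydroxyl traced to an oxirane, so that ring C is made last.
- Forward key step: epoxy ether A2 already carries the whole dihydrobenzofuran–methine half. Hexafluoroisopropanol or BF3·OEt2 activates the oxirane, and the single free ring D position ortho to O1 attacks its terminal carbon (6-endo Friedel–Crafts opening) to give A1.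
- In its favour: the C3–O bond is not touched, so C3 is carried over from the epoxide. Only one ring D position is free, so the regiochemistry is not in doubt. Either flavan configuration could be reached by choice of epoxide. A1 arrives with the 3-hydroxyl distinguished from the phenols, which the chosen plan cannot do; on these two points it is the better plan.
- Against it here: the flavan unit that 1 supplies ready-made must be built by asymmetric synthesis. The methine and furan C2 must already be present in A2, so none of the real difficulty is removed. The O1–C2 bond of A2 is a benzylic ether para to an oxygen of ring E and may ionise under the same activation, which threatens C2; 5-exo opening also competes.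
- Comparison: mechanistically both key steps are stereospecific displacements at carbon and are equal on that count. The alternative avoids an organolithium on a polybenzylated substrate, which is in its favour. In step economy it is clearly longer, and its decisive step acts on the most advanced intermediate.

Alternative 2: The cut takes furan O1–C2 and the methine–ring B bond together.
- Forward key step: ortho-allylphenol A4 (E alkene, ring D at its far end) and ring B triflate A5 react under zerovalent palladium with a bulky biaryl phosphine and base. The phenoxide adds anti to the palladium-activated alkene and reductive elimination joins ring B to the former alkene carbon. The product A3 is the same compound as 21.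
- In its favour: one step forms the furan ring, two bonds and both new stereocentres. Anti addition across the E alkene corresponds to the required relative configuration (furan C2 S with methine R, or the mirror pair). No strong base meets the benzyl ethers. It is the shortest plan considered. On all of these points it is better than the chosen route.
- Against it here: only the remote flavan centres distinguish the two alkene faces of A4, so both anti adducts must be expected unless a chiral ligand discriminates, and that is not established for internal alkenes of this kind. The carbon that must accept ring B sits on the di-ortho-oxygenated ring D, so β-hydride elimination and Heck-type products compete. A switch from anti to syn oxypalladation would invert the relative configuration.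
- Comparison: equal in the end game (same 21, same hydrogenolysis). Better in convergence and step count. Worse in control of absolute configuration, which the chosen plan sets one centre at a time by reagent, each with a chance of purification.

Alternative 3: The cut is the methine–furan C2 bond.
- Forward key step: acid ionises the C8 diarylmethanol A7 (free 7-hydroxyl) to an ortho-quinone methide over O7–C7–C8–CH. This adds across C2=C3 of benzofuran A8, methine carbon to furan C2 and O7 to furan C3, to give the cis-fused A6. The extra O7–C3 bond must later be cleaved reductively.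
- In its favour: the methine needs no prior stereocontrol, because ionisation planarises it and A7 can be used as a mixture. This is a real advantage over the chosen plan, which spends an asymmetric catalytic step on that centre. Two bonds form at once and the suprafacial addition fixes the relative configuration of methine and C2. It is highly convergent.
- Against it here: as an enol ether the benzofuran would be expected to bond through C3 to the methide carbon and take O7 at C2, the opposite orientation. The required sense depends on charge stabilisation at C3 by the ring A oxygens and is uncertain. Facial selectivity relative to the flavan centres is uncontrolled without a chiral acid. O7 must be freed selectively beside O5. The later O7–C3 cleavage must spare the flavan O1–C2 bond of the same type, and a cation at C3 could lose the C2 proton and aromatise, erasing C2.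
- Comparison: structurally it attacks the hardest bond directly and is shorter up to A6. Mechanistically it rests on two selectivities that the substrate does not secure, where the chosen plan rests on reagent control. The step saving is largely spent on O7 differentiation and the C–O cleavage, so the two plans are about equal in length.

Key step: step 10

Remarks on the chemistry (assumptions):
- sec-Butyllithium/(−)-sparteine is assumed to remove the pro-S hydrogen next to the carbamate oxygen of 9, as it does for simple primary O-alkyl carbamates. With boron capture under retention and migration under inversion this gives S at the boron-bearing carbon, which maps onto furan C2 of the target.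
- The configurations of 9 (methine R), 19 (boron-bearing carbon S, methine R) and 22 (furan C2 S, methine R, flavan 2R,3S) were checked against each other and agree.
- Ring A is carried as benzyl ethers from the first step, so one hydrogenolysis frees all nine hydroxyls.
- The sense of induction of the copper ligand in step 5 is to be assigned on 8; the ligand antipode that gives the R methine is the one used.

## Steps

Step 1
Reactants: 1 (+)-catechin
Product: 2 5,7,3',4'-tetra-O-benzyl-(+)-catechin
Conditions: BnBr (4.4 equiv), K2CO3, DMF, 0 °C → rt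
Reagents that add atoms: benzyl bromide, BrCc1ccccc1
Why: Williamson etherification of the four phenols under carbonate; the secondary 3-hydroxyl is not deprotonated, and the mild base and low temperature limit C-benzylation of ring D and epimerisation at flavan C2.

Step 2
Reactants: 2 5,7,3',4'-tetra-O-benzyl-(+)-catechin
Product: 3 8-bromo-5,7,3',4'-tetra-O-benzyl-(+)-catechin
Conditions: NBS (1.0 equiv), CH2Cl2, −78 °C → rt
Reagents that add atoms: N-bromosuccinimide, O=C1CCC(=O)N1Br
Why: Electrophilic aromatic bromination of the most electron-rich ring (D); in 5,7-di-O-benzyl flavans C8 is the more reactive free position, and the catechol ether ring E is far less nucleophilic.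

Step 3
Reactants: 3 8-bromo-5,7,3',4'-tetra-O-benzyl-(+)-catechin
Product: 4 8-bromo-3,5,7,3',4'-penta-O-benzyl-(+)-catechin
Conditions: NaH, BnBr, Bu4NI (cat.), DMF, 0 °C → rt
Reagents that add atoms: benzyl bromide, BrCc1ccccc1
Why: Williamson etherification of the secondary alkoxide; with the phenols capped no base-labile site remains, and the aryl bromide is inert.

Step 4
Reactants: 4 8-bromo-3,5,7,3',4'-penta-O-benzyl-(+)-catechin
Product: 5 8-vinyl-3,5,7,3',4'-penta-O-benzyl-(+)-catechin
Conditions: vinylboronic acid pinacol ester (1.5 equiv), Pd(OAc)2 (5 mol%), SPhos (10 mol%), K3PO4, toluene/H2O, 90 °C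
Reagents that add atoms: 4,4,5,5-tetramethyl-2-vinyl-1,3,2-dioxaborolane, C=CB1OC(C)(C)C(C)(C)O1
Why: Suzuki–Miyaura coupling; a bulky electron-rich biaryl phosphine is chosen because the bromide is electron-rich and flanked by two ortho oxygens.

Step 5
Reactants: 5 8-vinyl-3,5,7,3',4'-penta-O-benzyl-(+)-catechin; 6 4-bromo-1,2-bis(benzyloxy)benzene
Product: 8 (2R)-2-[3,4-bis(benzyloxy)phenyl]-2-(3,5,7,3',4'-penta-O-benzyl-(+)-catechin-8-yl)ethanol, via primary boronic ester 7 (not isolated)
Conditions: 6 (1.5 equiv), B2pin2 (1.5 equiv), CuCl/chiral sulfoxide–phosphine ligand (10 mol%), Pd(OAc)2/RuPhos (2 mol%), NaOtBu, THF, rt; silica plug; then NaOH aq., H2O2, THF, 0 °C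
Reagents that add atoms: bis(pinacolato)diboron, CC1(C)OB(OC1(C)C)B1OC(C)(C)C(C)(C)O1 (boron and pinacolate of 7); hydrogen peroxide, OO (oxygen of 8)
Why: Cooperative copper/palladium arylboration of a vinylarene: the chiral copper–boryl adds syn across the vinyl group with boron on the terminal carbon and copper on the benzylic carbon, the benzylic copper transmetalates stereospecifically to the aryl–palladium bromide formed from 6, and reductive elimination makes the methine–ring B bond. The methine configuration is set by the copper ligand and not by the remote flavan centres; oxidation of the C–B bond with retention then gives the primary alcohol without a carbonyl ever standing next to the methine.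

Step 6
Reactants: 8 (2R)-2-[3,4-bis(benzyloxy)phenyl]-2-(3,5,7,3',4'-penta-O-benzyl-(+)-catechin-8-yl)ethanol
Product: 9 (2R)-2-[3,4-bis(benzyloxy)phenyl]-2-(3,5,7,3',4'-penta-O-benzyl-(+)-catechin-8-yl)ethyl N,N-diisopropylcarbamate
Conditions: NaH, iPr2NCOCl, THF, 0 °C → reflux
Reagents that add atoms: N,N-diisopropylcarbamoyl chloride, CC(C)N(C(C)C)C(Cl)=O
Why: Acylation of the primary alkoxide by the carbamoyl chloride; the alkoxide has no elimination or migration pathway and the methine is not touched.

Step 7
Reactants: 10 1,3-bis(benzyloxy)-5-bromobenzene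
Product: 12 2-bromo-4,6-bis(benzyloxy)benzaldehyde, via aryl iminium chloride 11 (not isolated)
Conditions: POCl3, DMF, 0 → 60 °C; then NaOH aq.
Reagents that add atoms: N,N-dimethylformamide, CN(C)C=O (formyl carbon); water, O (formyl oxygen); phosphoryl chloride, O=P(Cl)(Cl)Cl (chloride of 11 only)
Why: Vilsmeier–Haack formylation; the chloroiminium ion attacks para to one benzyloxy group and ortho to the other, next to bromine, which is the established orientation for 1-bromo-3,5-dialkoxybenzenes, and hydrolysis of 11 gives the aldehyde.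

Step 8
Reactants: 12 2-bromo-4,6-bis(benzyloxy)benzaldehyde
Product: 13 (E)-N'-[2-bromo-4,6-bis(benzyloxy)benzylidene]-4-methylbenzenesulfonohydrazide
Conditions: TsNHNH2, MeOH, 60 °C
Reagents that add atoms: p-toluenesulfonyl hydrazide, Cc1ccc(cc1)S(=O)(=O)NN
Why: Condensation of the aldehyde with the sulfonyl hydrazide; the hydrazone of an aryl aldehyde forms readily and crystallises.

Step 9
Reactants: 13 (E)-N'-[2-bromo-4,6-bis(benzyloxy)benzylidene]-4-methylbenzenesulfonohydrazide
Product: 16 2-[2-bromo-4,6-bis(benzyloxy)benzyl]-4,4,5,5-tetramethyl-1,3,2-dioxaborolane, via aryldiazomethane 14 (not isolated), via geminal bis(boronate) 15 (not isolated)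
Conditions: NaH, B2pin2 (1.3 equiv), MeOH (5 equiv), toluene, 110 °C
Reagents that add atoms: bis(pinacolato)diboron, CC1(C)OB(OC1(C)C)B1OC(C)(C)C(C)(C)O1
Why: Bamford–Stevens decomposition of the hydrazone salt gives the diazo compound, whose carbon adds to boron and triggers a 1,2-boryl shift with loss of nitrogen; methanolysis of one C–B bond of the benzylic geminal bis(boronate) gives the benzylboronic ester. The reductive borylation uses no transition metal, so the aryl C–Br bond is untouched.

Step 10
Reactants: 9 (2R)-2-[3,4-bis(benzyloxy)phenyl]-2-(3,5,7,3',4'-penta-O-benzyl-(+)-catechin-8-yl)ethyl N,N-diisopropylcarbamate; 16 2-[2-bromo-4,6-bis(benzyloxy)benzyl]-4,4,5,5-tetramethyl-1,3,2-dioxaborolane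
Product: 19 2-{(2S,3R)-1-[2-bromo-4,6-bis(benzyloxy)phenyl]-3-[3,4-bis(benzyloxy)phenyl]-3-(3,5,7,3',4'-penta-O-benzyl-(+)-catechin-8-yl)propan-2-yl}-4,4,5,5-tetramethyl-1,3,2-dioxaborolane, via lithiated carbamate 17 (not isolated), via lithium boronate complex 18 (not isolated)
Conditions: sBuLi (1.0 equiv), (−)-sparteine (1.1 equiv), Et2O, −78 °C, 5 h; 16 (1.5 equiv), −78 °C, 1 h; MgBr2·OEt2, −78 °C → reflux, 12 h
Reagents that add atoms: sec-butyllithium, CCC(C)[Li] (lithium of 17 and 18 only; no atom of it remains in 19)
Why: sec-Butyllithium held by (−)-sparteine binds the carbamate carbonyl and removes the pro-S hydrogen of the adjacent CH2, giving the configurationally stable (S)-α-oxyalkyllithium 17. The boron of 16 captures 17 with retention to give the tetracoordinate boronate 18. On warming with MgBr2, which binds the carbamate, the ring A benzyl group shifts from boron to carbon antiperiplanar to the departing carbamate, that is with inversion, forming the furan C2–C3 bond and leaving boron on the S-configured future C2. The closest known reaction type is the sparteine-mediated lithiation–borylation (1,2-metallate rearrangement) of primary O-alkyl carbamates with pinacol boronic esters. No ring is closed. The new stereocentre is controlled by the diamine; the neighbouring methine only decides whether the pairing is matched. The step needs deprotonation at the carbamate CH2 and not at the more acidic methine or an O-benzyl CH2; this rests on precomplexation at the carbamate, diethyl ether as solvent, base as the limiting reagent, and the shielding and poor alignment of the methine C–H between the two ortho oxygens of ring D. The aryl bromide should survive because no free sec-butyllithium is left when 16 is added and boron capture is much faster than bromine–lithium exchange by the chelated carbanion; excess 16 prevents a second homologation of 19.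

Step 11
Reactants: 19 the secondary pinacol boronic ester
Product: 20 (2S,3R)-1-[2-bromo-4,6-bis(benzyloxy)phenyl]-3-[3,4-bis(benzyloxy)phenyl]-3-(3,5,7,3',4'-penta-O-benzyl-(+)-catechin-8-yl)propan-2-ol
Conditions: NaOH aq., H2O2, THF, 0 °C → rt
Reagents that add atoms: hydrogen peroxide, OO
Why: Hydroperoxide adds to boron and the alkyl group migrates from boron to oxygen with retention, so the S C–B carbon becomes the S carbinol; aryl bromide and benzyl ethers are inert to cold alkaline peroxide.

Step 12
Reactants: 20 the secondary alcohol with the ortho bromide on ring A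
Product: 21 (2S)-4,6-bis(benzyloxy)-2-{(R)-[3,4-bis(benzyloxy)phenyl](3,5,7,3',4'-penta-O-benzyl-(+)-catechin-8-yl)methyl}-2,3-dihydrobenzofuran
Conditions: CuI (10 mol%), 3,4,7,8-tetramethyl-1,10-phenanthroline (20 mol%), Cs2CO3, toluene, 110 °C
Reagents that add atoms: none
Why: Intramolecular Ullmann-type etherification: the copper alkoxide inserts into the ortho C–Br bond and reductive elimination closes the five-membered ring through the aryl C–O bond. The carbinol C–O bond is not broken, so furan C2 keeps S, and carbonate is too weak a base to touch the methine.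

Step 13
Reactants: 21 the nona-O-benzyl ether
Product: 22 (2R,3S)-2-(3,4-dihydroxyphenyl)-8-{(R)-(3,4-dihydroxyphenyl)[(2S)-4,6-dihydroxy-2,3-dihydrobenzofuran-2-yl]methyl}chromane-3,5,7-triol (target)
Conditions: H2 (1 atm), Pd(OH)2/C, THF/MeOH (degassed), rt
Reagents that add atoms: none
Why: Hydrogenolysis of the nine benzyl ethers (eight aryl, one alkyl); the cyclic flavan O1–C2 ether and the furan ether survive as in the usual deprotection of benzylated flavan-3-ols, and no stereocentre is touched.

## Compound list

1 | (+)-catechin, (2R,3S)-2-(3,4-dihydroxyphenyl)chromane-3,5,7-triol | O[C@H]1Cc2c(O)cc(O)cc2O[C@@H]1c1ccc(O)c(O)c1 | starting material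
2 | 5,7,3',4'-tetra-O-benzyl-(+)-catechin | c1c(OCc2ccccc2)cc(OCc2ccccc2)c2c1O[C@H](c1ccc(OCc3ccccc3)c(OCc3ccccc3)c1)[C@@H](O)C2 | intermediate
3 | 8-bromo-5,7,3',4'-tetra-O-benzyl-(+)-catechin | Brc1c(OCc2ccccc2)cc(OCc2ccccc2)c2c1O[C@H](c1ccc(OCc3ccccc3)c(OCc3ccccc3)c1)[C@@H](O)C2 | intermediate
4 | 8-bromo-3,5,7,3',4'-penta-O-benzyl-(+)-catechin | Brc1c(OCc2ccccc2)cc(OCc2ccccc2)c2c1O[C@H](c1ccc(OCc3ccccc3)c(OCc3ccccc3)c1)[C@@H](OCc1ccccc1)C2 | intermediate
5 | 8-vinyl-3,5,7,3',4'-penta-O-benzyl-(+)-catechin | C=Cc1c(OCc2ccccc2)cc(OCc2ccccc2)c2c1O[C@H](c1ccc(OCc3ccccc3)c(OCc3ccccc3)c1)[C@@H](OCc1ccccc1)C2 | intermediate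
6 | 4-bromo-1,2-bis(benzyloxy)benzene | Brc1ccc(OCc2ccccc2)c(OCc2ccccc2)c1 | starting material
7 | 2-{(2R)-2-[3,4-bis(benzyloxy)phenyl]-2-(penta-O-benzyl-(+)-catechin-8-yl)ethyl}-4,4,5,5-tetramethyl-1,3,2-dioxaborolane (primary boronic ester, not isolated) | CC1(C)OB(OC1(C)C)C[C@H](c1ccc(OCc2ccccc2)c(OCc2ccccc2)c1)c1c(OCc2ccccc2)cc(OCc2ccccc2)c2c1O[C@H](c1ccc(OCc3ccccc3)c(OCc3ccccc3)c1)[C@@H](OCc1ccccc1)C2 | intermediate
8 | (2R)-2-[3,4-bis(benzyloxy)phenyl]-2-(penta-O-benzyl-(+)-catechin-8-yl)ethanol | OC[C@H](c1ccc(OCc2ccccc2)c(OCc2ccccc2)c1)c1c(OCc2ccccc2)cc(OCc2ccccc2)c2c1O[C@H](c1ccc(OCc3ccccc3)c(OCc3ccccc3)c1)[C@@H](OCc1ccccc1)C2 | intermediate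
9 | (2R)-2-[3,4-bis(benzyloxy)phenyl]-2-(penta-O-benzyl-(+)-catechin-8-yl)ethyl N,N-diisopropylcarbamate | CC(C)N(C(C)C)C(=O)OC[C@H](c1ccc(OCc2ccccc2)c(OCc2ccccc2)c1)c1c(OCc2ccccc2)cc(OCc2ccccc2)c2c1O[C@H](c1ccc(OCc3ccccc3)c(OCc3ccccc3)c1)[C@@H](OCc1ccccc1)C2 | intermediate
10 | 1,3-bis(benzyloxy)-5-bromobenzene | Brc1cc(OCc2ccccc2)cc(OCc2ccccc2)c1 | starting material
11 | N-[2-bromo-4,6-bis(benzyloxy)benzylidene]-N-methylmethanaminium chloride (aryl iminium chloride, not isolated) | C[N+](C)=Cc1c(Br)cc(OCc2ccccc2)cc1OCc1ccccc1.[Cl-] | intermediate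
12 | 2-bromo-4,6-bis(benzyloxy)benzaldehyde | O=Cc1c(Br)cc(OCc2ccccc2)cc1OCc1ccccc1 | intermediate
13 | (E)-N'-[2-bromo-4,6-bis(benzyloxy)benzylidene]-4-methylbenzenesulfonohydrazide | Cc1ccc(cc1)S(=O)(=O)N/N=C/c1c(Br)cc(OCc2ccccc2)cc1OCc1ccccc1 | intermediate
14 | 1,5-bis(benzyloxy)-3-bromo-2-(diazomethyl)benzene (not isolated) | [N-]=[N+]=Cc1c(Br)cc(OCc2ccccc2)cc1OCc1ccccc1 | intermediate
15 | 2,2'-{[2-bromo-4,6-bis(benzyloxy)phenyl]methylene}bis(4,4,5,5-tetramethyl-1,3,2-dioxaborolane) (not isolated) | CC1(C)OB(OC1(C)C)C(B1OC(C)(C)C(C)(C)O1)c1c(Br)cc(OCc2ccccc2)cc1OCc1ccccc1 | intermediate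
16 | 2-[2-bromo-4,6-bis(benzyloxy)benzyl]-4,4,5,5-tetramethyl-1,3,2-dioxaborolane | CC1(C)OB(OC1(C)C)Cc1c(Br)cc(OCc2ccccc2)cc1OCc1ccccc1 | intermediate
17 | (1S,2R)-1-lithio derivative of carbamate 9, as its (−)-sparteine complex (not isolated) | CC(C)N(C(C)C)C(=O)O[C@@H]([Li])[C@H](c1ccc(OCc2ccccc2)c(OCc2ccccc2)c1)c1c(OCc2ccccc2)cc(OCc2ccccc2)c2c1O[C@H](c1ccc(OCc3ccccc3)c(OCc3ccccc3)c1)[C@@H](OCc1ccccc1)C2 | intermediate
18 | lithium boronate complex of 17 with 16: boron bears pinacolate, the ring A benzyl group and the (1S)-carbamoyloxyalkyl group (not isolated) | CC(C)N(C(C)C)C(=O)O[C@@H]([B-]1(Cc2c(Br)cc(OCc3ccccc3)cc2OCc2ccccc2)OC(C)(C)C(C)(C)O1)[C@H](c1ccc(OCc2ccccc2)c(OCc2ccccc2)c1)c1c(OCc2ccccc2)cc(OCc2ccccc2)c2c1O[C@H](c1ccc(OCc3ccccc3)c(OCc3ccccc3)c1)[C@@H](OCc1ccccc1)C2.[Li+] | intermediate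
19 | 2-{(2S,3R)-1-[2-bromo-4,6-bis(benzyloxy)phenyl]-3-[3,4-bis(benzyloxy)phenyl]-3-(penta-O-benzyl-(+)-catechin-8-yl)propan-2-yl}-4,4,5,5-tetramethyl-1,3,2-dioxaborolane | Brc1cc(OCc2ccccc2)cc(OCc2ccccc2)c1C[C@H](B2OC(C)(C)C(C)(C)O2)[C@H](c1ccc(OCc2ccccc2)c(OCc2ccccc2)c1)c1c(OCc2ccccc2)cc(OCc2ccccc2)c2c1O[C@H](c1ccc(OCc3ccccc3)c(OCc3ccccc3)c1)[C@@H](OCc1ccccc1)C2 | intermediate
20 | (2S,3R)-1-[2-bromo-4,6-bis(benzyloxy)phenyl]-3-[3,4-bis(benzyloxy)phenyl]-3-(penta-O-benzyl-(+)-catechin-8-yl)propan-2-ol | Brc1cc(OCc2ccccc2)cc(OCc2ccccc2)c1C[C@H](O)[C@H](c1ccc(OCc2ccccc2)c(OCc2ccccc2)c1)c1c(OCc2ccccc2)cc(OCc2ccccc2)c2c1O[C@H](c1ccc(OCc3ccccc3)c(OCc3ccccc3)c1)[C@@H](OCc1ccccc1)C2 | intermediate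
21 | (2S)-4,6-bis(benzyloxy)-2-{(R)-[3,4-bis(benzyloxy)phenyl](penta-O-benzyl-(+)-catechin-8-yl)methyl}-2,3-dihydrobenzofuran (nona-O-benzyl ether of the target) | C(c1ccccc1)Oc1cc(OCc2ccccc2)c2c(c1)O[C@H]([C@H](c1ccc(OCc3ccccc3)c(OCc3ccccc3)c1)c1c(OCc3ccccc3)cc(OCc3ccccc3)c3c1O[C@H](c1ccc(OCc4ccccc4)c(OCc4ccccc4)c1)[C@@H](OCc1ccccc1)C3)C2 | intermediate
22 | (2R,3S)-2-(3,4-dihydroxyphenyl)-8-{(R)-(3,4-dihydroxyphenyl)[(2S)-4,6-dihydroxy-2,3-dihydrobenzofuran-2-yl]methyl}chromane-3,5,7-triol | Oc1cc(O)c2c(c1)O[C@H]([C@H](c1ccc(O)c(O)c1)c1c(O)cc(O)c3c1O[C@H](c1ccc(O)c(O)c1)[C@@H](O)C3)C2 | target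

## Step count and least certain steps

Total: 13 steps. Longest linear sequence: 10 steps (steps 1–6, then 10–13); steps 7–9 form the three-step branch to 16.

Step 10 (key step).
- What may go wrong: metalation at the wrong site. The doubly benzylic methine, if deprotonated, would eliminate the carbamate to a 1,1-diarylethene. An O-benzyl CH2, if deprotonated, would undergo a 1,2-shift of the Wittig type. These C–H bonds are thermodynamically more acidic than the carbamate CH2, and the wanted deprotonation is slowed by the bulky neighbouring methine. Lesser risks are reversal of the crowded boronate before migration and a mismatch between (−)-sparteine and the methine.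
- Fallback (sets out from 8 and 12, returns at 20): oxidation of 8 with Dess–Martin periodinane (NaHCO3, CH2Cl2, 0 °C) gives (2R)-2,2-diarylacetaldehyde F1, which is used at once and cold because its α-hydrogen is labile. In parallel 12 is reduced (NaBH4) to 2-bromo-4,6-bis(benzyloxy)benzyl alcohol F2 and converted (SOCl2, CH2Cl2) into 2-bromo-4,6-bis(benzyloxy)benzyl chloride F3. Zinc insertion (Zn dust, LiCl, THF), which leaves the aryl bromide alone, gives the benzylic zinc chloride F4. Addition of F4 to F1 (THF, MgCl2, 0 °C) gives the carbinol F5 as a mixture of epimers at the new centre. Oxidation (Dess–Martin periodinane) gives the benzyl ketone F6. Reduction with LiBH(sBu)3 in THF at −78 °C should then follow the Felkin–Anh model, hydride entering anti to the bulky ring D substituent, which leads to the (2S,3R) alcohol 20. The price is two carbonyl compounds next to the methine, which must be handled cold and without base.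

Step 5.
- What may go wrong: slow borylcupration of the twisted, electron-rich vinyl group, so that the aryl bromide is diverted to direct borylation; protodecupration to the simple hydroboration product; or loss of facial selectivity if the hindered benzylic copper epimerises before a slow transmetalation.
- Fallback (sets out from 4, returns at 8): the tosylhydrazone F7 of commercial 3,4-bis(benzyloxy)acetophenone (TsNHNH2, MeOH) is cross-coupled with 4 under zerovalent palladium (Pd2(dba)3, XPhos, LiOtBu, dioxane, 100 °C; carbene migratory insertion, then β-hydride elimination) to give the 1,1-diarylethene F8. Hydroboration–oxidation (BH3·THF; NaOH, H2O2) gives 8 together with its methine epimer F9. The two are diastereomers because the catechin core is enantiopure, and they are separated by chromatography. Stereocontrol is given up in exchange for robust bond formation; the unwanted epimer is lost.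

Step 12.
- What may go wrong: slow C–O coupling of a hindered secondary alkoxide with an electron-rich aryl bromide, with hydrodebromination or oxidation of the alcohol to the ketone (which would also labilise the methine) taking over.
- Fallback (sets out from 9 and 16, returns at 21): the ring is closed with inversion at carbon instead. Step 10 is run with (+)-sparteine, which should give the (1R)-lithiated carbamate F10, the epimeric boronate complex F11 and, after migration, the (2R,3R) boronic ester F12. Miyaura borylation of its aryl bromide (B2pin2, PdCl2(dppf), KOAc, dioxane, 80 °C) gives the bis(boronic ester) F13. Alkaline H2O2 oxidises both C–B bonds to give the phenol–alcohol F14 with the (2R) carbinol. Mitsunobu cyclodehydration (PPh3, DIAD, THF, 0 °C) lets the phenoxide displace the activated carbinol oxygen with inversion, giving the (2S) dihydrobenzofuran 21. Elimination towards the methine hydrogen is the hazard of this route.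

Step 9.
- What may go wrong: the diazo intermediate decomposes by other paths at 110 °C, chiefly intramolecular C–H insertion into the neighbouring benzyloxy CH2 or azine formation; the electron-rich benzylboronate may also lose its second boron.
- Fallback (sets out from 10, returns at 16): iodination of 10 (N-iodosuccinimide, cat. CF3CO2H, MeCN), para to one benzyloxy group and next to bromine, gives 1,5-bis(benzyloxy)-3-bromo-2-iodobenzene F15. Chemoselective Suzuki–Miyaura coupling at the C–I bond with bis[(pinacolato)boryl]methane (Pd[P(tBu)3]2, KOH, dioxane/H2O, rt) gives 16.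

Step 13.
- What may go wrong: incomplete cleavage of nine ethers (the alkyl 3-O-benzyl last), catalyst poisoning by traces of copper, hydrogenolysis of the benzylic flavan O1–C2 bond on prolonged reaction, or air oxidation of the polyphenol during work-up.
- Fallback (sets out from 21, returns at 22): Lewis-acid debenzylation with BCl3 and pentamethylbenzene as cation scavenger (CH2Cl2, −78 °C), then methanol quench. This fallback makes no new compound (F0). Its risk is ionisation of the flavan O1–C2 bond.

## Further compounds

F1 | step 10 | (2R)-2-[3,4-bis(benzyloxy)phenyl]-2-(penta-O-benzyl-(+)-catechin-8-yl)acetaldehyde | O=C[C@H](c1ccc(OCc2ccccc2)c(OCc2ccccc2)c1)c1c(OCc2ccccc2)cc(OCc2ccccc2)c2c1O[C@H](c1ccc(OCc3ccccc3)c(OCc3ccccc3)c1)[C@@H](OCc1ccccc1)C2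
F2 | step 10 | 2-bromo-4,6-bis(benzyloxy)benzyl alcohol | OCc1c(Br)cc(OCc2ccccc2)cc1OCc1ccccc1
F3 | step 10 | 2-bromo-4,6-bis(benzyloxy)benzyl chloride | ClCc1c(Br)cc(OCc2ccccc2)cc1OCc1ccccc1
F4 | step 10 | [2-bromo-4,6-bis(benzyloxy)benzyl]zinc chloride | Cl[Zn]Cc1c(Br)cc(OCc2ccccc2)cc1OCc1ccccc1
F5 | step 10 | (2RS,3R)-1-[2-bromo-4,6-bis(benzyloxy)phenyl]-3-[3,4-bis(benzyloxy)phenyl]-3-(penta-O-benzyl-(+)-catechin-8-yl)propan-2-ol, mixture of carbinol epimers | Brc1cc(OCc2ccccc2)cc(OCc2ccccc2)c1CC(O)[C@H](c1ccc(OCc2ccccc2)c(OCc2ccccc2)c1)c1c(OCc2ccccc2)cc(OCc2ccccc2)c2c1O[C@H](c1ccc(OCc3ccccc3)c(OCc3ccccc3)c1)[C@@H](OCc1ccccc1)C2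
F6 | step 10 | (3R)-1-[2-bromo-4,6-bis(benzyloxy)phenyl]-3-[3,4-bis(benzyloxy)phenyl]-3-(penta-O-benzyl-(+)-catechin-8-yl)propan-2-one | Brc1cc(OCc2ccccc2)cc(OCc2ccccc2)c1CC(=O)[C@H](c1ccc(OCc2ccccc2)c(OCc2ccccc2)c1)c1c(OCc2ccccc2)cc(OCc2ccccc2)c2c1O[C@H](c1ccc(OCc3ccccc3)c(OCc3ccccc3)c1)[C@@H](OCc1ccccc1)C2
F7 | step 5 | (E)-N'-{1-[3,4-bis(benzyloxy)phenyl]ethylidene}-4-methylbenzenesulfonohydrazide | C/C(=N\NS(=O)(=O)c1ccc(C)cc1)c1ccc(OCc2ccccc2)c(OCc2ccccc2)c1
F8 | step 5 | 8-{1-[3,4-bis(benzyloxy)phenyl]vinyl}-3,5,7,3',4'-penta-O-benzyl-(+)-catechin | C=C(c1ccc(OCc2ccccc2)c(OCc2ccccc2)c1)c1c(OCc2ccccc2)cc(OCc2ccccc2)c2c1O[C@H](c1ccc(OCc3ccccc3)c(OCc3ccccc3)c1)[C@@H](OCc1ccccc1)C2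
F9 | step 5 | (2S)-2-[3,4-bis(benzyloxy)phenyl]-2-(penta-O-benzyl-(+)-catechin-8-yl)ethanol, methine epimer of 8 | OC[C@@H](c1ccc(OCc2ccccc2)c(OCc2ccccc2)c1)c1c(OCc2ccccc2)cc(OCc2ccccc2)c2c1O[C@H](c1ccc(OCc3ccccc3)c(OCc3ccccc3)c1)[C@@H](OCc1ccccc1)C2
F10 | step 12 | (1R,2R)-1-lithio derivative of carbamate 9, as its (+)-sparteine complex | CC(C)N(C(C)C)C(=O)O[C@H]([Li])[C@H](c1ccc(OCc2ccccc2)c(OCc2ccccc2)c1)c1c(OCc2ccccc2)cc(OCc2ccccc2)c2c1O[C@H](c1ccc(OCc3ccccc3)c(OCc3ccccc3)c1)[C@@H](OCc1ccccc1)C2
F11 | step 12 | lithium boronate complex of F10 with 16, (1R)-carbamoyloxyalkyl group on boron | CC(C)N(C(C)C)C(=O)O[C@H]([B-]1(Cc2c(Br)cc(OCc3ccccc3)cc2OCc2ccccc2)OC(C)(C)C(C)(C)O1)[C@H](c1ccc(OCc2ccccc2)c(OCc2ccccc2)c1)c1c(OCc2ccccc2)cc(OCc2ccccc2)c2c1O[C@H](c1ccc(OCc3ccccc3)c(OCc3ccccc3)c1)[C@@H](OCc1ccccc1)C2.[Li+]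
F12 | step 12 | (2R,3R) epimer of boronic ester 19 | Brc1cc(OCc2ccccc2)cc(OCc2ccccc2)c1C[C@@H](B2OC(C)(C)C(C)(C)O2)[C@H](c1ccc(OCc2ccccc2)c(OCc2ccccc2)c1)c1c(OCc2ccccc2)cc(OCc2ccccc2)c2c1O[C@H](c1ccc(OCc3ccccc3)c(OCc3ccccc3)c1)[C@@H](OCc1ccccc1)C2
F13 | step 12 | (2R,3R) bis(boronic ester): aryl pinacol boronate in place of the bromine of F12 | CC1(C)OB(OC1(C)C)c1cc(OCc2ccccc2)cc(OCc2ccccc2)c1C[C@@H](B1OC(C)(C)C(C)(C)O1)[C@H](c1ccc(OCc2ccccc2)c(OCc2ccccc2)c1)c1c(OCc2ccccc2)cc(OCc2ccccc2)c2c1O[C@H](c1ccc(OCc3ccccc3)c(OCc3ccccc3)c1)[C@@H](OCc1ccccc1)C2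
F14 | step 12 | (2R,3R)-1-[2-hydroxy-4,6-bis(benzyloxy)phenyl]-3-[3,4-bis(benzyloxy)phenyl]-3-(penta-O-benzyl-(+)-catechin-8-yl)propan-2-ol | Oc1cc(OCc2ccccc2)cc(OCc2ccccc2)c1C[C@@H](O)[C@H](c1ccc(OCc2ccccc2)c(OCc2ccccc2)c1)c1c(OCc2ccccc2)cc(OCc2ccccc2)c2c1O[C@H](c1ccc(OCc3ccccc3)c(OCc3ccccc3)c1)[C@@H](OCc1ccccc1)C2
F15 | step 9 | 1,5-bis(benzyloxy)-3-bromo-2-iodobenzene | Ic1c(Br)cc(OCc2ccccc2)cc1OCc1ccccc1
F0 | step 13 | none | none
A1 | alternative 1 | octa-O-benzyl ether of the target with free flavan 3-hydroxyl | C(c1ccccc1)Oc1cc(OCc2ccccc2)c2c(c1)O[C@H]([C@H](c1ccc(OCc3ccccc3)c(OCc3ccccc3)c1)c1c(OCc3ccccc3)cc(OCc3ccccc3)c3c1O[C@H](c1ccc(OCc4ccccc4)c(OCc4ccccc4)c1)[C@@H](O)C3)C2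
A2 | alternative 1 | ring D aryl ether of 1-[3,4-bis(benzyloxy)phenyl]-2,3-epoxypropan-1-ol carrying the benzylated dihydrobenzofuran–methine unit ortho to the ether oxygen, configured as in A1 | C(c1ccccc1)Oc1cc(OCc2ccccc2)c2c(c1)O[C@H]([C@H](c1ccc(OCc3ccccc3)c(OCc3ccccc3)c1)c1c(OCc3ccccc3)cc(OCc3ccccc3)cc1O[C@H](c1ccc(OCc3ccccc3)c(OCc3ccccc3)c1)[C@@H]1CO1)C2
A3 | alternative 2 | nona-O-benzyl ether of the target (identical with 21) | C(c1ccccc1)Oc1cc(OCc2ccccc2)c2c(c1)O[C@H]([C@H](c1ccc(OCc3ccccc3)c(OCc3ccccc3)c1)c1c(OCc3ccccc3)cc(OCc3ccccc3)c3c1O[C@H](c1ccc(OCc4ccccc4)c(OCc4ccccc4)c1)[C@@H](OCc1ccccc1)C3)C2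
A4 | alternative 2 | 3,5-bis(benzyloxy)-2-[(E)-3-(penta-O-benzyl-(+)-catechin-8-yl)prop-2-enyl]phenol | Oc1cc(OCc2ccccc2)cc(OCc2ccccc2)c1C/C=C/c1c(OCc2ccccc2)cc(OCc2ccccc2)c2c1O[C@H](c1ccc(OCc3ccccc3)c(OCc3ccccc3)c1)[C@@H](OCc1ccccc1)C2
A5 | alternative 2 | 3,4-bis(benzyloxy)phenyl trifluoromethanesulfonate | FC(F)(F)S(=O)(=O)Oc1ccc(OCc2ccccc2)c(OCc2ccccc2)c1
A6 | alternative 3 | cis-fused cycloadduct, benzylated target skeleton with flavan O7 bonded to furan C3 | C(c1ccccc1)Oc1cc(OCc2ccccc2)c2c(c1)O[C@@H]3[C@H](c1ccc(OCc4ccccc4)c(OCc4ccccc4)c1)c1c(O[C@H]23)cc(OCc4ccccc4)c4c1O[C@H](c1ccc(OCc5ccccc5)c(OCc5ccccc5)c1)[C@@H](OCc1ccccc1)C4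
A7 | alternative 3 | 8-{[3,4-bis(benzyloxy)phenyl](hydroxy)methyl}-3,5,3',4'-tetra-O-benzyl-(+)-catechin (7-hydroxyl free, carbinol epimer mixture) | OC(c1ccc(OCc2ccccc2)c(OCc2ccccc2)c1)c1c(O)cc(OCc2ccccc2)c2c1O[C@H](c1ccc(OCc3ccccc3)c(OCc3ccccc3)c1)[C@@H](OCc1ccccc1)C2
A8 | alternative 3 | 4,6-bis(benzyloxy)benzofuran | C(c1ccccc1)Oc1cc(OCc2ccccc2)c2ccoc2c1
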